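**Retrosynthetic overview**

- The strategy rests on the end ring: a cyclohexene (C1–C6) whose endocyclic C4=C5 bond is conjugated to the exocyclic, trisubstituted C6=C7 bond, with C8 cis to the gem-dimethyl carbon C1 (6E); C3 is S.
- The C2-symmetric target is cut at the two sp2–sp2 bonds C11–C12 and C11'–C12' (two-fold Suzuki coupling, then removal of both TBS groups), giving two C15 dienylboronates 19 and the central C10 diiodotetraene 27.
- Each ring is formed by a palladium-catalysed reductive 6-exo-dig cyclisation of the acyclic (S,Z)-iodo dienyne 15 (C5–C6 bond, hydride to C7) to the retro-dienyl bis-silyl ether 16.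
- 15 comes from ynone 11 (asymmetric transfer hydrogenation sets C3; hydroalumination–iodination sets the Z iodide); 11 comes from Sonogashira coupling of alkyne ester 8 with iodide 4 and a Weinreb/propynyl sequence.
- Ring order: the cyclohexene ring is the only ring formed, once, at the C14 stage (step 11), before chain extension and dimerisation.

Key step: step 11

Assumption: (E)-pent-2-en-4-yn-1-ol is taken as commercial and propyne enters as its commercial Grignard reagent MeC≡CMgBr; positions are given in carotenoid numbering (ring C1–C6, chain C7–C15).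

**Route**

Step 1
Reactants: 1 prop-2-yn-1-ol
Product: 3 (E)-3-iodo-2-methylprop-2-en-1-ol, via alkenylalane 2 (not isolated)
Conditions: Me3Al, Cp2ZrCl2, CH2Cl2, 0 °C to rt; then I2, THF, −30 °C
Reagents that add atoms: trimethylaluminium C[Al](C)C; iodine II
Why: Zirconium-catalysed Negishi carboalumination adds methyl and aluminium syn across the terminal alkyne with aluminium at the terminus, and iodinolysis with retention should give the E iodide.

Step 2
Reactants: 3 (E)-3-iodo-2-methylprop-2-en-1-ol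
Product: 4 triethyl{[(2E)-3-iodo-2-methylprop-2-en-1-yl]oxy}silane
Conditions: Et3SiCl, imidazole, CH2Cl2, 0 °C
Reagents that add atoms: chlorotriethylsilane CC[Si](Cl)(CC)CC
Why: Standard silylation of a primary allylic alcohol gives a TES ether that can later be removed in the presence of a secondary TBS ether.

Step 3
Reactants: 5 methyl 3,3-dimethylpent-4-enoate
Product: 7 methyl 3,3-dimethyl-4-oxobutanoate, via ozonide 6 (not isolated)
Conditions: O3, CH2Cl2, −78 °C; then PPh3, −78 °C to rt
Reagents that add atoms: ozone [O-][O+]=O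
Why: Ozonolysis with reductive work-up cleaves the terminal vinyl group to the non-enolisable neopentyl aldehyde without touching the ester.

Step 4
Reactants: 7 methyl 3,3-dimethyl-4-oxobutanoate
Product: 8 methyl 3,3-dimethylpent-4-ynoate
Conditions: dimethyl (1-diazo-2-oxopropyl)phosphonate, K2CO3, MeOH, 0 °C to rt
Reagents that add atoms: dimethyl (1-diazo-2-oxopropyl)phosphonate COP(=O)(OC)C(=[N+]=[N-])C(C)=O
Why: Seyferth–Gilbert homologation in the Ohira–Bestmann form converts the quaternary aldehyde into the terminal alkyne under conditions mild enough for the methyl ester (a bromination–elimination of 5 is avoided because the ester enolate would close a cyclopropane).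

Step 5
Reactants: 8 methyl 3,3-dimethylpent-4-ynoate; 4 triethyl{[(2E)-3-iodo-2-methylprop-2-en-1-yl]oxy}silane
Product: 9 methyl (6E)-3,3,7-trimethyl-8-[(triethylsilyl)oxy]oct-6-en-4-ynoate
Conditions: PdCl2(PPh3)2, CuI, Et3N, THF, rt, degassed
Reagents that add atoms: none
Why: Sonogashira coupling joins the tert-alkyl acetylene to the alkenyl iodide with retention of the E geometry and forms the C7–C8 bond.

Step 6
Reactants: 9 methyl (6E)-3,3,7-trimethyl-8-[(triethylsilyl)oxy]oct-6-en-4-ynoate
Product: 10 (6E)-N-methoxy-N,3,3,7-tetramethyl-8-[(triethylsilyl)oxy]oct-6-en-4-ynamide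
Conditions: MeNH(OMe)·HCl, i-PrMgCl, THF, −20 °C to 0 °C
Reagents that add atoms: N,O-dimethylhydroxylamine hydrochloride CNOC.Cl
Why: Aminolysis of the methyl ester by the magnesium amide formed in the flask is the standard direct route to a Weinreb amide.

Step 7
Reactants: 10 (6E)-N-methoxy-N,3,3,7-tetramethyl-8-[(triethylsilyl)oxy]oct-6-en-4-ynamide
Product: 11 (9E)-6,6,10-trimethyl-11-[(triethylsilyl)oxy]undec-9-ene-2,7-diyn-4-one
Conditions: MeC≡CMgBr, THF, 0 °C; poured into cold aq. NH4Cl
Reagents that add atoms: 1-propynylmagnesium bromide CC#C[Mg]Br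
Why: Weinreb ketone synthesis: the chelated tetrahedral adduct survives until the quench, so a single propynyl group is added and the ynone is not attacked further.

Step 8
Reactants: 11 (9E)-6,6,10-trimethyl-11-[(triethylsilyl)oxy]undec-9-ene-2,7-diyn-4-one
Product: 12 (4S,9E)-6,6,10-trimethyl-11-[(triethylsilyl)oxy]undec-9-ene-2,7-diyn-4-ol
Conditions: Ru(p-cymene)[(S,S)-TsNCHPhCHPhNH] (1 mol%), i-PrOH, rt
Reagents that add atoms: none
Why: Noyori asymmetric transfer hydrogenation of the alkynyl ketone, in which the (S,S)-ligand should direct hydride to the carbonyl face that gives the S carbinol (carotenoid C3) while the alkynes and the alkene stay untouched.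

Step 9
Reactants: 12 (4S,9E)-6,6,10-trimethyl-11-[(triethylsilyl)oxy]undec-9-ene-2,7-diyn-4-ol
Product: 14 (2Z,4S,9E)-2-iodo-6,6,10-trimethyl-11-[(triethylsilyl)oxy]undeca-2,9-dien-7-yn-4-ol, via cyclic alkenylaluminate 13 (not isolated)
Conditions: NaAlH2(OCH2CH2OMe)2, THF, 0 °C to rt; EtOAc; then I2, −78 °C to 0 °C
Reagents that add atoms: iodine II
Why: Alkoxide-directed trans-hydroalumination of the propargylic alkyne places hydrogen on C4 and aluminium on C5 in a five-membered alkoxyaluminate, and iodinolysis with retention should give the Z iodide (I cis to C3), the more distant enyne being out of reach of the directing alkoxide.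

Step 10
Reactants: 14 (2Z,4S,9E)-2-iodo-6,6,10-trimethyl-11-[(triethylsilyl)oxy]undeca-2,9-dien-7-yn-4-ol
Product: 15 tert-butyl{[(2Z,4S,9E)-2-iodo-6,6,10-trimethyl-11-(triethylsilyloxy)undeca-2,9-dien-7-yn-4-yl]oxy}dimethylsilane
Conditions: t-BuMe2SiCl, imidazole, DMF, rt
Reagents that add atoms: tert-butylchlorodimethylsilane CC(C)(C)[Si](C)(C)Cl
Why: Silylation of the secondary allylic alcohol gives the TBS ether that is carried to the last step.

Step 11
Reactants: 15 tert-butyl{[(2Z,4S,9E)-2-iodo-6,6,10-trimethyl-11-(triethylsilyloxy)undeca-2,9-dien-7-yn-4-yl]oxy}dimethylsilane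
Product: 16 tert-butyldimethyl{[(1S,4E)-3,5,5-trimethyl-4-{(2E)-3-methyl-4-[(triethylsilyl)oxy]but-2-en-1-ylidene}cyclohex-2-en-1-yl]oxy}silane
Conditions: Pd(OAc)2 (10 mol%), PPh3 (20 mol%), HCO2Na (3 equiv), DMF, 60 °C, degassed, dark
Reagents that add atoms: none
Why: Zerovalent palladium inserts into the C5–I bond with retention, the alkenylpalladium iodide adds syn across the tethered C6≡C7 alkyne (C5 to C6, palladium to C7), and formate then replaces iodide, loses CO2 and delivers hydride to C7 by reductive elimination with retention. This is the known intramolecular reductive Heck reaction (cyclic carbopalladation followed by hydride capture) of alkenyl halides with alkynes. The one ring closed is the cyclohexene C1–C6, by 6-exo-dig closure, favoured over 7-endo by the three-atom tether, by the Z alkene that holds C3 and the C5–Pd bond cis, and by the gem-dimethyl group at C1. No stereocentre is created, and C3 (S) lies away from the reacting atoms and is carried through unchanged. The selectivity needed is the geometry of C6=C7: because C5 and hydrogen arrive on the same side, C8 must end cis to C1 (6E), and the fixed Z geometry of the iodoalkene keeps C4=C5 endocyclic. Excess formate and a moderate temperature are chosen so that hydride capture outruns E/Z isomerisation of the dienylpalladium, while fast ring closure outpaces direct reduction of the C–I bond.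

Step 12
Reactants: 16 tert-butyldimethyl{[(1S,4E)-3,5,5-trimethyl-4-{(2E)-3-methyl-4-[(triethylsilyl)oxy]but-2-en-1-ylidene}cyclohex-2-en-1-yl]oxy}silane
Product: 17 (2E,4E)-4-[(4S)-4-{[tert-butyl(dimethyl)silyl]oxy}-2,6,6-trimethylcyclohex-2-en-1-ylidene]-2-methylbut-2-en-1-ol
Conditions: pyridinium p-toluenesulfonate (cat.), MeOH/CH2Cl2, 0 °C
Reagents that add atoms: none
Why: Mild acid-catalysed methanolysis should cleave the primary TES ether far faster than the secondary TBS ether.

Step 13
Reactants: 17 (2E,4E)-4-[(4S)-4-{[tert-butyl(dimethyl)silyl]oxy}-2,6,6-trimethylcyclohex-2-en-1-ylidene]-2-methylbut-2-en-1-ol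
Product: 18 (2E,4E)-4-[(4S)-4-{[tert-butyl(dimethyl)silyl]oxy}-2,6,6-trimethylcyclohex-2-en-1-ylidene]-2-methylbut-2-enal
Conditions: MnO2, CH2Cl2, rt, dark
Reagents that add atoms: none
Why: Neutral allylic oxidation with MnO2 gives the conjugated C14 trienal without acid or base that could move the retro double bonds.

Step 14
Reactants: 18 (2E,4E)-4-[(4S)-4-{[tert-butyl(dimethyl)silyl]oxy}-2,6,6-trimethylcyclohex-2-en-1-ylidene]-2-methylbut-2-enal
Product: 19 tert-butyldimethyl{[(1S,4E)-3,5,5-trimethyl-4-[(2E,4E)-3-methyl-5-(4,4,5,5-tetramethyl-1,3,2-dioxaborolan-2-yl)penta-2,4-dien-1-ylidene]cyclohex-2-en-1-yl]oxy}silane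
Conditions: CrCl2, LiI, Cl2CHB(pin), THF, rt, dark
Reagents that add atoms: 2-(dichloromethyl)-4,4,5,5-tetramethyl-1,3,2-dioxaborolane ClC(Cl)B1OC(C)(C)C(C)(C)O1
Why: Takai-type olefination with the geminal dichromium boryl reagent made from divalent chromium should convert the aldehyde into the E alkenylboronate (C10=C11) under neutral conditions.

Step 15
Reactants: 20 (E)-pent-2-en-4-yn-1-ol
Product: 22 (2E,4E)-5-iodo-4-methylpenta-2,4-dien-1-ol, via dienylalane 21 (not isolated)
Conditions: Me3Al, Cp2ZrCl2, CH2Cl2, 0 °C to rt; then I2, THF, −30 °C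
Reagents that add atoms: trimethylaluminium C[Al](C)C; iodine II
Why: Negishi carboalumination of the conjugated terminal enyne adds methyl and aluminium syn, and iodinolysis with retention should give the E trisubstituted iodide that becomes C12=C13.

Step 16
Reactants: 22 (2E,4E)-5-iodo-4-methylpenta-2,4-dien-1-ol
Product: 23 (2E,4E)-5-iodo-4-methylpenta-2,4-dienal
Conditions: MnO2, CH2Cl2, rt
Reagents that add atoms: none
Why: Allylic oxidation with MnO2 gives the dienal without touching the alkenyl iodide.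

Step 17
Reactants: 3 (E)-3-iodo-2-methylprop-2-en-1-ol
Product: 24 (1E)-3-bromo-1-iodo-2-methylprop-1-ene
Conditions: CBr4, PPh3, CH2Cl2, 0 °C
Reagents that add atoms: carbon tetrabromide BrC(Br)(Br)Br
Why: Appel bromination converts the primary allylic alcohol into the bromide without allylic transposition or loss of alkene geometry.

Step 18
Reactants: 24 (1E)-3-bromo-1-iodo-2-methylprop-1-ene
Product: 25 diethyl [(2E)-3-iodo-2-methylprop-2-en-1-yl]phosphonate
Conditions: P(OEt)3, neat, 100 °C
Reagents that add atoms: triethyl phosphite CCOP(OCC)OCC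
Why: Michaelis–Arbuzov reaction at the allylic bromide, the alkenyl iodide being inert to phosphite without a metal catalyst.

Step 19
Reactants: 25 diethyl [(2E)-3-iodo-2-methylprop-2-en-1-yl]phosphonate; 23 (2E,4E)-5-iodo-4-methylpenta-2,4-dienal
Product: 27 (1E,3E,5E,7E)-1,8-diiodo-2,7-dimethylocta-1,3,5,7-tetraene, via lithiated phosphonate 26 (not isolated)
Conditions: LiN(SiMe3)2, THF, −78 °C; then 23, −78 °C to 0 °C, dark
Reagents that add atoms: none
Why: Horner–Wadsworth–Emmons olefination of the allylic phosphonate anion (an amide base avoids iodine–lithium exchange) should form the new disubstituted alkene E and give the symmetric C10 unit C12–C12'.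

Step 20
Reactants: 19 the C15 dienylboronate (2.2 equiv); 27 (1E,3E,5E,7E)-1,8-diiodo-2,7-dimethylocta-1,3,5,7-tetraene
Product: 28 (3S,3'S)-3,3'-bis(tert-butyldimethylsilyloxy)-4',5'-didehydro-4,5'-retro-β,β-carotene
Conditions: Pd(PPh3)4 (10 mol%), TlOEt, THF/H2O, rt, degassed, dark
Reagents that add atoms: none
Why: Two-fold Suzuki–Miyaura coupling forms C11–C12 and C11'–C12' with retention at all four sp2 carbons, TlOEt allowing transmetalation at room temperature so that the polyene is not heated.

Step 21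
Reactants: 28 (3S,3'S)-3,3'-bis(tert-butyldimethylsilyloxy)-4',5'-didehydro-4,5'-retro-β,β-carotene
Product: 29 (3S,3'S)-4',5'-didehydro-4,5'-retro-β,β-carotene-3,3'-diol (CNP0349476.1)
Conditions: Bu4NF, THF, 0 °C to rt, dark
Reagents that add atoms: none
Why: Fluoride cleaves both TBS ethers under non-acidic conditions, so the allylic C3 and C3' alcohols are not ionised and their configuration is kept.

**Compound list**

1 | prop-2-yn-1-ol | C#CCO | starting material
2 | dimethylalane of (E)-2-methyl-3-alumino-prop-2-en-1-ol dimethylaluminium alkoxide | C[Al](C)/C=C(\C)CO[Al](C)C | intermediate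
3 | (E)-3-iodo-2-methylprop-2-en-1-ol | OC/C(C)=C/I | intermediate
4 | triethyl{[(2E)-3-iodo-2-methylprop-2-en-1-yl]oxy}silane | CC[Si](CC)(CC)OC/C(C)=C/I | intermediate
5 | methyl 3,3-dimethylpent-4-enoate | COC(=O)CC(C)(C)C=C | starting material
6 | methyl 3-methyl-3-(1,2,4-trioxolan-3-yl)butanoate | COC(=O)CC(C)(C)C1OCOO1 | intermediate
7 | methyl 3,3-dimethyl-4-oxobutanoate | COC(=O)CC(C)(C)C=O | intermediate
8 | methyl 3,3-dimethylpent-4-ynoate | COC(=O)CC(C)(C)C#C | intermediate
9 | methyl (6E)-3,3,7-trimethyl-8-[(triethylsilyl)oxy]oct-6-en-4-ynoate | COC(=O)CC(C)(C)C#C/C=C(\C)CO[Si](CC)(CC)CC | intermediate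
10 | (6E)-N-methoxy-N,3,3,7-tetramethyl-8-[(triethylsilyl)oxy]oct-6-en-4-ynamide | CON(C)C(=O)CC(C)(C)C#C/C=C(\C)CO[Si](CC)(CC)CC | intermediate
11 | (9E)-6,6,10-trimethyl-11-[(triethylsilyl)oxy]undec-9-ene-2,7-diyn-4-one | CC#CC(=O)CC(C)(C)C#C/C=C(\C)CO[Si](CC)(CC)CC | intermediate
12 | (4S,9E)-6,6,10-trimethyl-11-[(triethylsilyl)oxy]undec-9-ene-2,7-diyn-4-ol | CC#C[C@@H](O)CC(C)(C)C#C/C=C(\C)CO[Si](CC)(CC)CC | intermediate
13 | sodium cyclic alkoxy(alkenyl)bis(2-methoxyethoxy)aluminate from 12 (Al on C5, O on C3) | [Na+].COCCO[Al-]1(OCCOC)O[C@@H](CC(C)(C)C#C/C=C(\C)CO[Si](CC)(CC)CC)C=C1C | intermediate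
14 | (2Z,4S,9E)-2-iodo-6,6,10-trimethyl-11-[(triethylsilyl)oxy]undeca-2,9-dien-7-yn-4-ol | C/C(I)=C/[C@@H](O)CC(C)(C)C#C/C=C(\C)CO[Si](CC)(CC)CC | intermediate
15 | tert-butyl{[(2Z,4S,9E)-2-iodo-6,6,10-trimethyl-11-(triethylsilyloxy)undeca-2,9-dien-7-yn-4-yl]oxy}dimethylsilane | C/C(I)=C/[C@@H](O[Si](C)(C)C(C)(C)C)CC(C)(C)C#C/C=C(\C)CO[Si](CC)(CC)CC | intermediate
16 | tert-butyldimethyl{[(1S,4E)-3,5,5-trimethyl-4-{(2E)-3-methyl-4-[(triethylsilyl)oxy]but-2-en-1-ylidene}cyclohex-2-en-1-yl]oxy}silane | CC1=C[C@@H](O[Si](C)(C)C(C)(C)C)CC(C)(C)\C1=C/C=C(\C)CO[Si](CC)(CC)CC | intermediate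
17 | (2E,4E)-4-[(4S)-4-{[tert-butyl(dimethyl)silyl]oxy}-2,6,6-trimethylcyclohex-2-en-1-ylidene]-2-methylbut-2-en-1-ol | CC1=C[C@@H](O[Si](C)(C)C(C)(C)C)CC(C)(C)\C1=C/C=C(\C)CO | intermediate
18 | (2E,4E)-4-[(4S)-4-{[tert-butyl(dimethyl)silyl]oxy}-2,6,6-trimethylcyclohex-2-en-1-ylidene]-2-methylbut-2-enal | CC1=C[C@@H](O[Si](C)(C)C(C)(C)C)CC(C)(C)\C1=C/C=C(\C)C=O | intermediate
19 | tert-butyldimethyl{[(1S,4E)-3,5,5-trimethyl-4-[(2E,4E)-3-methyl-5-(4,4,5,5-tetramethyl-1,3,2-dioxaborolan-2-yl)penta-2,4-dien-1-ylidene]cyclohex-2-en-1-yl]oxy}silane | CC1=C[C@@H](O[Si](C)(C)C(C)(C)C)CC(C)(C)\C1=C/C=C(C)/C=C/B2OC(C)(C)C(C)(C)O2 | intermediate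
20 | (E)-pent-2-en-4-yn-1-ol | C#C/C=C/CO | starting material
21 | dimethylalane of (2E,4E)-5-alumino-4-methylpenta-2,4-dien-1-ol dimethylaluminium alkoxide | C[Al](C)/C=C(C)/C=C/CO[Al](C)C | intermediate
22 | (2E,4E)-5-iodo-4-methylpenta-2,4-dien-1-ol | OC/C=C/C(C)=C/I | intermediate
23 | (2E,4E)-5-iodo-4-methylpenta-2,4-dienal | O=C/C=C/C(C)=C/I | intermediate
24 | (1E)-3-bromo-1-iodo-2-methylprop-1-ene | BrC/C(C)=C/I | intermediate
25 | diethyl [(2E)-3-iodo-2-methylprop-2-en-1-yl]phosphonate | CCOP(=O)(OCC)C/C(C)=C/I | intermediate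
26 | lithium salt of the α-carbanion of 25 | [Li+].CCOP(=O)(OCC)[CH-]/C(C)=C/I | intermediate
27 | (1E,3E,5E,7E)-1,8-diiodo-2,7-dimethylocta-1,3,5,7-tetraene | I/C=C(C)/C=C/C=C/C(C)=C/I | intermediate
28 | (3S,3'S)-3,3'-bis(tert-butyldimethylsilyloxy)-4',5'-didehydro-4,5'-retro-β,β-carotene | CC1=C[C@@H](O[Si](C)(C)C(C)(C)C)CC(C)(C)\C1=C/C=C(C)/C=C/C=C(C)/C=C/C=C/C(C)=C/C=C/C(C)=C/C=C1/C(C)=C[C@@H](O[Si](C)(C)C(C)(C)C)CC1(C)C | intermediate
29 | (3S,3'S)-4',5'-didehydro-4,5'-retro-β,β-carotene-3,3'-diol | CC1=C[C@@H](O)CC(C)(C)\C1=C/C=C(C)/C=C/C=C(C)/C=C/C=C/C(C)=C/C=C/C(C)=C/C=C1/C(C)=C[C@@H](O)CC1(C)C | target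

**Step count**

Total steps: 21. Longest linear sequence: 14 steps (5 → 7 → 8 → 9 → 10 → 11 → 12 → 14 → 15 → 16 → 17 → 18 → 19 → 28 → 29).

**Steps most likely to fail**

1. Step 11 (reductive cyclisation). Hydride may be transferred to the alkenylpalladium iodide before ring closure, giving plain deiodination, or the dienylpalladium may isomerise about C6=C7 before hydride capture, eroding the 6E geometry. Fallback: C–C bond formation is separated from hydrogen delivery. Setting out from 15, a borylative 6-exo-dig cyclisation with bis(pinacolato)diboron (Pd(PPh3)4, KOAc, dioxane, 80 °C; carbopalladation followed by Miyaura-type boryl transfer, with no hydride source present) should give the C7 pinacol boronate of 16 with boron cis to C5, tert-butyldimethyl{[(1S,4E)-3,5,5-trimethyl-4-{(2E)-3-methyl-1-(4,4,5,5-tetramethyl-1,3,2-dioxaborolan-2-yl)-4-[(triethylsilyl)oxy]but-2-en-1-ylidene}cyclohex-2-en-1-yl]oxy}silane F1. Stereoretentive protodeboronation of this boronate with AgF in THF/MeOH/H2O at rt then comes back to the route at 16.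

2. Step 20 (two-fold Suzuki coupling). The dienylboronate may protodeboronate under the basic aqueous conditions, the reaction may stall after the first coupling, or the growing polyene may isomerise or degrade. Fallback: the polarity is reversed and the coupling is run without base. Setting out from 18, Takai iodo-olefination (CrCl2, CHI3, THF, 0 °C) should give the C15 dienyl iodide tert-butyl{[(1S,4E)-4-[(2E,4E)-5-iodo-3-methylpenta-2,4-dien-1-ylidene]-3,5,5-trimethylcyclohex-2-en-1-yl]oxy}dimethylsilane F2. Setting out from 27, two-fold iodine–lithium exchange (t-BuLi, Et2O, −78 °C) and quenching with Bu3SnCl should give (1E,3E,5E,7E)-2,7-dimethyl-1,8-bis(tributylstannyl)octa-1,3,5,7-tetraene F3. A two-fold Stille coupling of the iodide (2 equiv) with the bis-stannane (Pd2(dba)3, AsPh3, DMF/THF, rt, dark) comes back to the route at 28.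

3. Step 14 (chromium boryl-olefination). The bulky geminal dichromium reagent may add slowly to the α-branched, fully conjugated trienal, divalent chromium may instead reduce or pinacol-couple the aldehyde, and E selectivity may fall. Fallback: the boronate is made through an alkyne. Setting out from 18, Colvin homologation (Me3SiCHN2, LiN(i-Pr)2, THF, −78 °C to rt) should give the terminal enyne tert-butyldimethyl{[(1S,4E)-3,5,5-trimethyl-4-[(2E)-3-methylpent-2-en-4-yn-1-ylidene]cyclohex-2-en-1-yl]oxy}silane F4. Syn-hydroboration of its terminal alkyne with pinacolborane (Cp2Zr(H)Cl cat., Et3N, CH2Cl2, rt) comes back to the route at 19.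

Further compounds
F1 | step 11 | tert-butyldimethyl{[(1S,4E)-3,5,5-trimethyl-4-{(2E)-3-methyl-1-(4,4,5,5-tetramethyl-1,3,2-dioxaborolan-2-yl)-4-[(triethylsilyl)oxy]but-2-en-1-ylidene}cyclohex-2-en-1-yl]oxy}silane | CC1=C[C@@H](O[Si](C)(C)C(C)(C)C)CC(C)(C)\C1=C(B2OC(C)(C)C(C)(C)O2)/C=C(\C)CO[Si](CC)(CC)CC
F2 | step 20 | tert-butyl{[(1S,4E)-4-[(2E,4E)-5-iodo-3-methylpenta-2,4-dien-1-ylidene]-3,5,5-trimethylcyclohex-2-en-1-yl]oxy}dimethylsilane | CC1=C[C@@H](O[Si](C)(C)C(C)(C)C)CC(C)(C)\C1=C/C=C(C)/C=C/I
F3 | step 20 | (1E,3E,5E,7E)-2,7-dimethyl-1,8-bis(tributylstannyl)octa-1,3,5,7-tetraene | CCCC[Sn](CCCC)(CCCC)/C=C(C)/C=C/C=C/C(C)=C/[Sn](CCCC)(CCCC)CCCC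
F4 | step 14 | tert-butyldimethyl{[(1S,4E)-3,5,5-trimethyl-4-[(2E)-3-methylpent-2-en-4-yn-1-ylidene]cyclohex-2-en-1-yl]oxy}silane | CC1=C[C@@H](O[Si](C)(C)C(C)(C)C)CC(C)(C)\C1=C/C=C(\C)C#C
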